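Assumption: the given SMILES is read as the (3S) enantiomer (CIP order at C3: C2 > quinone carbon > C4 > H), and the route is built for that configuration.

## Retrosynthetic overview

1. The quinone is unveiled last: mild oxidation of the ring B hydroquinone, which comes from global MOM removal of a tris-MOM isoflavan.
2. The C3–aryl bond and the C3 stereocentre come from one enantioselective Pd-catalysed reductive Heck (hydroarylation) of a ring A 2H-chromene with a ring B aryl iodide.
3. The 2H-chromene (pyran ring C, closed before the coupling) comes from an aryl propargyl ether Claisen/electrocyclisation of 3,4-dimethoxy-2-(methoxymethoxy)phenol.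
4. The aryl iodide comes from MOM-directed lithiation/iodination of bis-MOM 2,3-dimethoxyhydroquinone, itself made from 2,3-dimethoxyphenol through the quinone.
5. Both branches diverge from 2,3-dimethoxyphenol, made from catechol via veratrole; rings A and B are aromatic from the start.

## Route

Step 1
Reactants: 1 catechol (benzene-1,2-diol)
Product: 2 veratrole (1,2-dimethoxybenzene)
Conditions: MeI, K2CO3, acetone, reflux
Reagents that add atoms: iodomethane, CI
Why: Williamson O-methylation of both phenols.

Step 2
Reactants: 2 veratrole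
Product: 5 2,3-dimethoxyphenol, via 2,3-dimethoxyphenyllithium 3 (not isolated), via dimethyl 2,3-dimethoxyphenylboronate 4 (not isolated)
Conditions: n-BuLi, TMEDA, Et2O, 0 °C to rt; B(OMe)3, −78 °C to rt; NaOH, 30% H2O2, 0 °C; acidic work-up
Reagents that add atoms: n-butyllithium, [Li]CCCC; trimethyl borate, COB(OC)OC; hydrogen peroxide, OO
Why: Directed ortho-metalation next to OMe puts lithium into 3, borylation puts boron into 4, and oxidative C–B to C–O conversion with H2O2 supplies the phenol oxygen of 5.

Step 3
Reactants: 5 2,3-dimethoxyphenol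
Product: 6 1,2-dimethoxy-3-(methoxymethoxy)benzene
Conditions: NaH, MOMCl, DMF, 0 °C to rt
Reagents that add atoms: chloromethyl methyl ether, COCCl
Why: Williamson-type O-alkylation of the phenoxide installs MOM, which is both the acid-labile protecting group for the future 8-OH and a strong ortho-directing group.

Step 4
Reactants: 6 1,2-dimethoxy-3-(methoxymethoxy)benzene
Product: 9 3,4-dimethoxy-2-(methoxymethoxy)phenol, via aryllithium 7 (not isolated), via dimethyl arylboronate 8 (not isolated)
Conditions: n-BuLi, THF, 0 °C; B(OMe)3, −78 °C to rt; NaOH, 30% H2O2, 0 °C; NH4Cl work-up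
Reagents that add atoms: n-butyllithium, [Li]CCCC; trimethyl borate, COB(OC)OC; hydrogen peroxide, OO
Why: Directed ortho-metalation occurs at the only position ortho to the chelating OMOM group (a stronger director than OMe) to give 7, and borylation to 8 followed by oxidation with H2O2 installs the oxygen that becomes O1.

Step 5
Reactants: 9 3,4-dimethoxy-2-(methoxymethoxy)phenol; 10 propargyl bromide (3-bromoprop-1-yne)
Product: 11 1,2-dimethoxy-3-(methoxymethoxy)-4-(prop-2-yn-1-yloxy)benzene
Conditions: K2CO3, acetone, reflux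
Reagents that add atoms: none
Why: Williamson etherification of the phenol with a primary propargylic bromide.

Step 6
Reactants: 11 1,2-dimethoxy-3-(methoxymethoxy)-4-(prop-2-yn-1-yloxy)benzene
Product: 13 6,7-dimethoxy-8-(methoxymethoxy)-2H-chromene, via ortho-allenylphenol 12 (not isolated)
Conditions: PhNEt2, 210 °C
Reagents that add atoms: none
Why: Aryl propargyl ether Claisen rearrangement to the single free ortho position, then 1,5-H shift and oxa-6π electrocyclisation, closes the pyran ring.

Step 7
Reactants: 5 2,3-dimethoxyphenol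
Product: 14 2,3-dimethoxy-1,4-benzoquinone
Conditions: (KSO3)2NO, KH2PO4, H2O/acetone, rt
Reagents that add atoms: dipotassium nitrosodisulfonate, [K+].[K+].[O]N(S(=O)(=O)[O-])S(=O)(=O)[O-]
Why: Teuber oxidation of a phenol with a free para position gives the para-quinone.

Step 8
Reactants: 14 2,3-dimethoxy-1,4-benzoquinone
Product: 15 2,3-dimethoxybenzene-1,4-diol
Conditions: Na2S2O4, H2O/EtOAc, rt
Reagents that add atoms: none
Why: Dithionite reduction of a quinone to its hydroquinone.

Step 9
Reactants: 15 2,3-dimethoxybenzene-1,4-diol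
Product: 16 2,3-dimethoxy-1,4-bis(methoxymethoxy)benzene
Conditions: NaH, MOMCl, DMF, 0 °C to rt, under Ar
Reagents that add atoms: chloromethyl methyl ether, COCCl
Why: Double Williamson-type O-alkylation masks the hydroquinone as a bis-MOM ether that directs the next lithiation and is later removed together with the ring A MOM group.

Step 10
Reactants: 16 2,3-dimethoxy-1,4-bis(methoxymethoxy)benzene
Product: 18 1-iodo-3,4-dimethoxy-2,5-bis(methoxymethoxy)benzene, via aryllithium 17 (not isolated)
Conditions: n-BuLi, THF, −78 to 0 °C; I2, −78 °C to rt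
Reagents that add atoms: n-butyllithium, [Li]CCCC; iodine, II
Why: MOM-directed ortho-lithiation (the two free positions are equivalent by symmetry) gives 17, the only compound that holds lithium, and iodinolysis of its C–Li bond gives 18.

Step 11
Reactants: 13 6,7-dimethoxy-8-(methoxymethoxy)-2H-chromene; 18 1-iodo-3,4-dimethoxy-2,5-bis(methoxymethoxy)benzene (1.3 equiv)
Product: 19 (3S)-3-[3,4-dimethoxy-2,5-bis(methoxymethoxy)phenyl]-6,7-dimethoxy-8-(methoxymethoxy)-3,4-dihydro-2H-chromene
Conditions: Pd(dba)2 (5 mol %), tBu-PHOX [4-tert-butyl-2-(2-diphenylphosphinophenyl)-4,5-dihydrooxazole] (6 mol %, its enantiomer chosen for the (3S) product), HCO2Na (2 equiv), DMSO/ethylene glycol 4:1, 60 °C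
Reagents that add atoms: none
Why: Proposed new method: an enantioselective intermolecular reductive Heck (formal hydroarylation) of a 2H-chromene, in which 18 adds oxidatively to zerovalent palladium carrying the chiral P,N ligand, the aryl group is delivered to C3 in an enantiodetermining syn-carbopalladation that puts palladium on benzylic C4 (an η3-benzyl species with no syn β-hydrogen, since H3 is anti to Pd), and formate exchange, loss of CO2 and C–H reductive elimination then give the C4 methylene; the closest known reaction types are the palladium-mediated oxyarylation of 2H-chromenes to pterocarpans (same insertion regiochemistry) and the enantioselective reductive Heck hydroarylation of norbornenes with formate; the sense of induction cannot be predicted with confidence, so it is to be established by correlation with the hydrogenation-derived sample of the fallback.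

Step 12
Reactants: 19 (3S)-3-[3,4-dimethoxy-2,5-bis(methoxymethoxy)phenyl]-6,7-dimethoxy-8-(methoxymethoxy)-3,4-dihydro-2H-chromene
Product: 21 target quinone 5-[(3S)-8-hydroxy-6,7-dimethoxy-3,4-dihydro-2H-chromen-3-yl]-2,3-dimethoxycyclohexa-2,5-diene-1,4-dione, via hydroquinone 20 (not isolated)
Conditions: 3 M HCl, MeOH, 45 °C, degassed, under Ar; extractive work-up; then Ag2O (1.2 equiv), EtOAc, rt
Reagents that add atoms: none
Why: Acid-catalysed acetal exchange to methanol removes all three MOM groups, and the para-hydroquinone is then oxidised selectively by Ag2O because it is far more easily oxidised than the ring A monophenol; C3 is untouched, so the (3S) configuration is retained.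

## Compound list

1 | catechol (benzene-1,2-diol) | Oc1ccccc1O | starting material
2 | veratrole (1,2-dimethoxybenzene) | COc1ccccc1OC | intermediate
3 | (2,3-dimethoxyphenyl)lithium | [Li]c1cccc(OC)c1OC | intermediate
4 | dimethyl (2,3-dimethoxyphenyl)boronate | COB(OC)c1cccc(OC)c1OC | intermediate
5 | 2,3-dimethoxyphenol | COc1cccc(O)c1OC | intermediate
6 | 1,2-dimethoxy-3-(methoxymethoxy)benzene | COCOc1cccc(OC)c1OC | intermediate
7 | [3,4-dimethoxy-2-(methoxymethoxy)phenyl]lithium | [Li]c1ccc(OC)c(OC)c1OCOC | intermediate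
8 | dimethyl [3,4-dimethoxy-2-(methoxymethoxy)phenyl]boronate | COB(OC)c1ccc(OC)c(OC)c1OCOC | intermediate
9 | 3,4-dimethoxy-2-(methoxymethoxy)phenol | COCOc1c(O)ccc(OC)c1OC | intermediate
10 | propargyl bromide (3-bromoprop-1-yne) | C#CCBr | starting material
11 | 1,2-dimethoxy-3-(methoxymethoxy)-4-(prop-2-yn-1-yloxy)benzene | C#CCOc1ccc(OC)c(OC)c1OCOC | intermediate
12 | 3,4-dimethoxy-2-(methoxymethoxy)-6-(propa-1,2-dien-1-yl)phenol | C=C=Cc1cc(OC)c(OC)c(OCOC)c1O | intermediate
13 | 6,7-dimethoxy-8-(methoxymethoxy)-2H-chromene | COCOc1c(OC)c(OC)cc2C=CCOc12 | intermediate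
14 | 2,3-dimethoxy-1,4-benzoquinone | COC1=C(OC)C(=O)C=CC1=O | intermediate
15 | 2,3-dimethoxybenzene-1,4-diol | COc1c(O)ccc(O)c1OC | intermediate
16 | 2,3-dimethoxy-1,4-bis(methoxymethoxy)benzene | COCOc1ccc(OCOC)c(OC)c1OC | intermediate
17 | [3,4-dimethoxy-2,5-bis(methoxymethoxy)phenyl]lithium | [Li]c1cc(OCOC)c(OC)c(OC)c1OCOC | intermediate
18 | 1-iodo-3,4-dimethoxy-2,5-bis(methoxymethoxy)benzene | COCOc1cc(I)c(OCOC)c(OC)c1OC | intermediate
19 | (3S)-3-[3,4-dimethoxy-2,5-bis(methoxymethoxy)phenyl]-6,7-dimethoxy-8-(methoxymethoxy)-3,4-dihydro-2H-chromene | COCOc1cc([C@H]2COc3c(cc(OC)c(OC)c3OCOC)C2)c(OCOC)c(OC)c1OC | intermediate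
20 | 2-[(3S)-8-hydroxy-6,7-dimethoxy-3,4-dihydro-2H-chromen-3-yl]-5,6-dimethoxybenzene-1,4-diol | COc1c(OC)c(O)c([C@H]2COc3c(cc(OC)c(OC)c3O)C2)cc1O | intermediate
21 | 5-[(3S)-8-hydroxy-6,7-dimethoxy-3,4-dihydro-2H-chromen-3-yl]-2,3-dimethoxycyclohexa-2,5-diene-1,4-dione | COC1=C(OC)C(=O)C([C@H]2COc3c(cc(OC)c(OC)c3O)C2)=CC1=O | target

## Step count and risks

Total step count: 12. Longest linear sequence: 8 (steps 1, 2, 3, 4, 5, 6, 11, 12; the other branch, steps 1, 2, 7, 8, 9, 10, 11, 12, is also 8).

Step 11 (the proposed new hydroarylation) is the most likely to fail. The risks are aryl delivery to C4 with ring opening, simple reduction of 18 to 16, and insufficient enantioselectivity. The fallback uses known chemistry, sets out from 13 and 16 and comes back at 19. Chromene 13 is treated with NBS in wet DMSO at 0 °C to give racemic trans-3-bromo-6,7-dimethoxy-8-(methoxymethoxy)chroman-4-ol F1. Syn-dehydration of F1 across the cis H3/OH pair with Burgess reagent (Et3N+SO2N−CO2Me) in toluene at 60 °C gives 3-bromo-6,7-dimethoxy-8-(methoxymethoxy)-2H-chromene F2. In parallel, 16 is lithiated with n-BuLi, quenched with B(OiPr)3 and hydrolysed with aqueous NH4Cl to give [3,4-dimethoxy-2,5-bis(methoxymethoxy)phenyl]boronic acid F3. Suzuki–Miyaura coupling of F2 with F3 (Pd(OAc)2, SPhos, K3PO4, toluene/H2O, 80 °C) gives 3-[3,4-dimethoxy-2,5-bis(methoxymethoxy)phenyl]-6,7-dimethoxy-8-(methoxymethoxy)-2H-chromene F4. Asymmetric hydrogenation of this isoflav-3-ene with [Ir(cod)(L)]B[3,5-(CF3)2C6H3]4 (L = a chiral phosphine–oxazoline, antipode chosen for 3S), H2 at 50 bar in CH2Cl2, gives 19.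

Step 12 (global MOM removal and selective oxidation) is the second risk. Two very electron-rich rings are exposed to acid and formaldehyde equivalents, and the ring A phenol could be over-oxidised. The fallback switches to orthogonal protection so that the hydroquinone is only generated under neutral conditions; it sets out from 15 and 13 and comes back at 21. Hydroquinone 15 is benzylated (BnBr, K2CO3, DMF) to 1,4-bis(benzyloxy)-2,3-dimethoxybenzene F5. Iodination (NIS, catalytic CF3CO2H, MeCN) gives 1,4-bis(benzyloxy)-2-iodo-5,6-dimethoxybenzene F6. Coupling of F6 with 13 under the conditions of step 11 gives (3S)-3-[2,5-bis(benzyloxy)-3,4-dimethoxyphenyl]-6,7-dimethoxy-8-(methoxymethoxy)-3,4-dihydro-2H-chromene F7. The single MOM group is removed while ring B is still masked (HCl, MeOH, rt) to give (3S)-3-[2,5-bis(benzyloxy)-3,4-dimethoxyphenyl]-6,7-dimethoxy-3,4-dihydro-2H-chromen-8-ol F8. Hydrogenolysis (H2, Pd/C (palladium on carbon), EtOAc) gives hydroquinone 20, which is oxidised in the same flask with Ag2O to 21.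

Step 6 (thermal Claisen cyclisation) is the third risk. At 210 °C the MOM acetal may not survive, and 2-methylbenzofuran formation or polymerisation can compete. The fallback builds the pyran ring by an intramolecular Wittig reaction instead; it sets out from 9, bypasses steps 5 and 6 and comes back at 13. Magnesium-mediated ortho-formylation of 9 (MgCl2, Et3N, paraformaldehyde, MeCN, reflux) at its only free ortho position gives 2-hydroxy-4,5-dimethoxy-3-(methoxymethoxy)benzaldehyde F9. Schweizer annulation of F9 with vinyltriphenylphosphonium bromide (NaH, DMF, rt to 60 °C; phenoxide conjugate addition, then intramolecular Wittig olefination) gives 13.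

## Further compounds

F1 | step 11 | trans-3-bromo-6,7-dimethoxy-8-(methoxymethoxy)chroman-4-ol (racemic, one enantiomer drawn) | COCOc1c(OC)c(OC)cc2[C@H](O)[C@@H](Br)COc12
F2 | step 11 | 3-bromo-6,7-dimethoxy-8-(methoxymethoxy)-2H-chromene | COCOc1c(OC)c(OC)cc2C=C(Br)COc12
F3 | step 11 | [3,4-dimethoxy-2,5-bis(methoxymethoxy)phenyl]boronic acid | COCOc1cc(B(O)O)c(OCOC)c(OC)c1OC
F4 | step 11 | 3-[3,4-dimethoxy-2,5-bis(methoxymethoxy)phenyl]-6,7-dimethoxy-8-(methoxymethoxy)-2H-chromene | COCOc1cc(C2=Cc3cc(OC)c(OC)c(OCOC)c3OC2)c(OCOC)c(OC)c1OC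
F5 | step 12 | 1,4-bis(benzyloxy)-2,3-dimethoxybenzene | COc1c(OCc2ccccc2)ccc(OCc2ccccc2)c1OC
F6 | step 12 | 1,4-bis(benzyloxy)-2-iodo-5,6-dimethoxybenzene | COc1c(OCc2ccccc2)cc(I)c(OCc2ccccc2)c1OC
F7 | step 12 | (3S)-3-[2,5-bis(benzyloxy)-3,4-dimethoxyphenyl]-6,7-dimethoxy-8-(methoxymethoxy)-3,4-dihydro-2H-chromene | COc1c(OCc2ccccc2)cc([C@H]2COc3c(cc(OC)c(OC)c3OCOC)C2)c(OCc2ccccc2)c1OC
F8 | step 12 | (3S)-3-[2,5-bis(benzyloxy)-3,4-dimethoxyphenyl]-6,7-dimethoxy-3,4-dihydro-2H-chromen-8-ol | COc1c(OCc2ccccc2)cc([C@H]2COc3c(cc(OC)c(OC)c3O)C2)c(OCc2ccccc2)c1OC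
F9 | step 6 | 2-hydroxy-4,5-dimethoxy-3-(methoxymethoxy)benzaldehyde | COCOc1c(O)c(C=O)cc(OC)c1OC
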